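## Retrosynthetic overview
1. The target comes from global MOM removal of a tri-MOM flavanone. This is the last step and does not touch the C2 stereocentre.
2. The C ring and the (2S) centre come from a catalytic enantioselective intramolecular oxa-Michael addition of the single free phenol of a chalcone. This is the new step.
3. The chalcone comes from Claisen–Schmidt condensation of an A-ring acetophenone and a B-ring chromene salicylaldehyde. The acetophenone already carries the prenyl group and has only the prenyl-distal OH free. The aldehyde is MOM-protected.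
4. The A ring is made from phloroacetophenone by C-prenylation and then O-differentiation. The B-ring pyran is made from 2,4-dihydroxybenzaldehyde by propargylation and Claisen/6π cyclization.
5. Ring-formation order: B-ring pyran first, then A-ring prenylation, then the pyranone C ring last.

Assumptions:
- (a) Phloroacetophenone mono-C-prenylates at C3, and a modest yield is accepted.
- (b) The propargyl-ether cyclization goes at C5, para to the 2-OH, to give the linear chromene.
- (c) The enantiomer of catalyst 16 that gives 2S is chosen by screening.
- (d) Catalyst 16 is prepared by standard literature procedures from commercial tert-leucine-derived building blocks. It is treated as a starting material.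

## Route

**Step 1**
Reactants: 1 (2,4,6-trihydroxyacetophenone), 2 (prenyl bromide)
Product: 3 (1-(2,4,6-trihydroxy-3-prenylphenyl)ethanone)
Conditions: KOH, H2O/MeOH, 0 °C → rt, 24 h
Reagents that add atoms: prenyl bromide, CC(C)=CCBr
Why: Phenolate C-alkylation in protic medium puts one prenyl on C3 (the two ortho carbons are equivalent by symmetry). O-alkylation and diprenylation are minor and removed by chromatography.

**Step 2**
Reactants: 3, 4 (chloromethyl methyl ether, MOMCl)
Product: 5 (1-(2,6-dihydroxy-4-MOMO-3-prenylphenyl)ethanone)
Conditions: MOMCl (1.05 equiv), i-Pr2NEt, CH2Cl2, 0 °C → rt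
Reagents that add atoms: MOMCl, COCCl
Why: Only the 4-OH is acidic and not chelated to the carbonyl, so it is protected selectively (MOM ether formation).

**Step 3**
Reactants: 5, 6 (TBSCl)
Product: 7 (6-OTBS ether, 2-OH free)
Conditions: TBSCl (1.1 equiv), imidazole, DMF, 0 °C → rt
Reagents that add atoms: TBSCl, C[Si](C)(Cl)C(C)(C)C
Why: The OH flanked by the ring H is far less hindered than the OH next to the prenyl group, so the bulky silyl chloride goes there (steric silylation).

**Step 4**
Reactants: 7, 4 (MOMCl)
Product: 8 (2-OMOM, 6-OTBS, 4-OMOM, 3-prenyl acetophenone)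
Conditions: NaH, THF/DMF, 0 °C, short reaction time; then MOMCl, 0 °C → rt
Reagents that add atoms: MOMCl, COCCl
Why: The hindered, chelated phenoxide is alkylated by the small, reactive MOMCl (Williamson-type MOM protection).

**Step 5**
Reactants: 8
Product: 9 (1-[2-hydroxy-4,6-bis(MOMO)-5-prenylphenyl]ethanone)
Conditions: TBAF, AcOH, THF, 0 °C, 30 min
Reagents that add atoms: none
Why: Fluoride removes the aryl silyl ether, and the AcOH buffer protects the MOM groups. This leaves the prenyl-distal OH as the only free phenol, which fixes the 6-prenyl regiochemistry of the later ring closure (desilylation).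

**Step 6**
Reactants: 10 (2,4-dihydroxybenzaldehyde), 11 (3-chloro-3-methylbut-1-yne)
Product: 12 (2-hydroxy-4-[(2-methylbut-3-yn-2-yl)oxy]benzaldehyde)
Conditions: DBU, CuI (cat.), MeCN, 0 °C → rt
Reagents that add atoms: 3-chloro-3-methylbut-1-yne, CC(C)(Cl)C#C
Why: The 2-OH is chelated to the aldehyde, so only the 4-OH is alkylated (Cu-mediated propargylation of phenols).

**Step 7**
Reactants: 12
Product: 13 (7-hydroxy-2,2-dimethyl-2H-chromene-6-carbaldehyde)
Conditions: PhNEt2, 210 °C, 3 h, sealed tube, Ar
Reagents that add atoms: none
Why: Aryl propargyl ether Claisen [3,3], then 1,5-H shift and oxa-6π electrocyclization build the 2,2-dimethylchromene. Cyclization at C5 (para to the 2-OH, unhindered) gives the linear isomer.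

**Step 8**
Reactants: 13, 4 (MOMCl)
Product: 14 (7-MOMO-2,2-dimethyl-2H-chromene-6-carbaldehyde)
Conditions: NaH, THF/DMF, 0 °C; then MOMCl, 0 °C → rt
Reagents that add atoms: MOMCl, COCCl
Why: MOM protection of the chelated phenol keeps the B-ring oxygen from taking part in the later steps.

**Step 9**
Reactants: 9, 14
Product: 15 ((E)-chalcone)
Conditions: KOH, EtOH/H2O, 25–40 °C, 48–72 h; sat. NH4Cl work-up
Reagents that add atoms: none
Why: Claisen–Schmidt aldol condensation. The free 6′-OH stays as its chelated phenoxide under these conditions, which disfavours spontaneous racemic cyclization. The E-enone is formed.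

**Step 10**
Reactants: 15, 16 (chiral bifunctional iminophosphorane catalyst)
Product: 17 ((2S)-5,7,2′-tris(MOMO)-6-prenyl flavanone with 4′,5′-dimethylchromene ring)
Conditions: 16 (10 mol %, the enantiomer that gives 2S), MTBE, 0.05 M, 4 Å MS, –20 °C, 72 h
Reagents that add atoms: none (catalyst)
Why: Proposed new method: intramolecular enantioselective oxa-Michael (6-endo-trig) cyclization. The iminophosphorane deprotonates the lone free phenol to give a tight iminophosphonium phenoxide ion pair, while the thiourea N–H bonds hold the enone and control which enone face the oxygen attacks (this sets the 2S centre), and the iminophosphonium N–H then protonates the enolate. The substrate is a strongly push–pull deactivated chalcone, with an o-OMOM and p-alkoxy B ring and a twisted dialkoxy-flanked ketone. The closest known reactions are bifunctional iminophosphorane oxa-Michael additions to unactivated esters and amides and thiourea-catalysed flavanone formation from simple 2′-hydroxychalcones. The low temperature and the absence of any product phenol (no 5-OH chelation to acidify C3) slow the retro-Michael reaction that would erode ee.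

**Step 11**
Reactants: 17
Product: 18 (target)
Conditions: ZnBr2, n-PrSH, CH2Cl2, 0 °C, 15 min
Reagents that add atoms: none
Why: Thiol-assisted Lewis-acid MOM cleavage is mild and non-basic, and it does not touch the prenyl group, the chromene or the flavanone C2 centre (MOM deprotection).

## Compound list
1 | 2,4,6-trihydroxyacetophenone | CC(=O)c1c(O)cc(O)cc1O | starting material
2 | prenyl bromide | CC(C)=CCBr | starting material
3 | 1-(2,4,6-trihydroxy-3-prenylphenyl)ethanone | CC(=O)c1c(O)cc(O)c(CC=C(C)C)c1O | intermediate
4 | chloromethyl methyl ether | COCCl | starting material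
5 | 4-MOM, 3-prenyl-2,6-dihydroxyacetophenone | CC(=O)c1c(O)cc(OCOC)c(CC=C(C)C)c1O | intermediate
6 | TBSCl | C[Si](C)(Cl)C(C)(C)C | starting material
7 | 6-OTBS, 2-OH, 4-OMOM, 3-prenyl acetophenone | CC(=O)c1c(O[Si](C)(C)C(C)(C)C)cc(OCOC)c(CC=C(C)C)c1O | intermediate
8 | 6-OTBS, 2,4-bis(OMOM), 3-prenyl acetophenone | CC(=O)c1c(O[Si](C)(C)C(C)(C)C)cc(OCOC)c(CC=C(C)C)c1OCOC | intermediate
9 | 2-hydroxy-4,6-bis(MOMO)-5-prenylacetophenone | CC(=O)c1c(O)cc(OCOC)c(CC=C(C)C)c1OCOC | intermediate
10 | 2,4-dihydroxybenzaldehyde | O=Cc1ccc(O)cc1O | starting material
11 | 3-chloro-3-methylbut-1-yne | CC(C)(Cl)C#C | starting material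
12 | 2-hydroxy-4-(2-methylbut-3-yn-2-yloxy)benzaldehyde | O=Cc1ccc(OC(C)(C)C#C)cc1O | intermediate
13 | 7-hydroxy-2,2-dimethyl-2H-chromene-6-carbaldehyde | O=Cc1cc2C=CC(C)(C)Oc2cc1O | intermediate
14 | 7-MOMO-2,2-dimethyl-2H-chromene-6-carbaldehyde | O=Cc1cc2C=CC(C)(C)Oc2cc1OCOC | intermediate
15 | (E)-chalcone, tri-MOM, 6′-OH free | COCOc1cc2OC(C)(C)C=Cc2cc1/C=C/C(=O)c1c(O)cc(OCOC)c(CC=C(C)C)c1OCOC | intermediate
16 | tert-leucinol-derived thiourea–iminophosphorane (BIMP) catalyst, one enantiomer, drawn without its configuration | CC(C)(C)C(CNC(=S)Nc1cc(C(F)(F)F)cc(C(F)(F)F)c1)N=P(c1ccc(OC)cc1)(c1ccc(OC)cc1)c1ccc(OC)cc1 | starting material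
17 | (2S)-tri-MOM flavanone | CC(C)=CCc1c(OCOC)cc2c(c1OCOC)C(=O)C[C@@H](c1cc3c(cc1OCOC)OC(C)(C)C=C3)O2 | intermediate
18 | target | CC(C)=CCc1c(O)cc2c(c1O)C(=O)C[C@@H](c1cc3c(cc1O)OC(C)(C)C=C3)O2 | target

## Totals
Total steps: 11. Longest linear sequence: 8 (steps 1–5, 9, 10, 11 from compound 1). The B-ring arm (steps 6–8) is convergent.

## Three steps most likely to fail
1. **Step 10 (proposed new step).** The deactivated chalcone may react too slowly, or the ee may erode through retro-Michael reaction. Fallback: cyclize 15 to racemic 17 (NaOAc, EtOH, reflux) and resolve by preparative chiral-phase SFC/HPLC (known chemistry). Then finish with step 11 and assign 2S by [α]D/CD against the natural product.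
2. **Step 1.** Mono-C-prenylation could give low yields through O-prenylation and diprenylation. Fallback: build the prenylated ring from 1,3,5-tris(MOMO)benzene by ortho-lithiation/prenylation (n-BuLi, prenyl bromide, CuI). A second lithiation and N-methoxy-N-methylacetamide then give the tri-MOM acetophenone. The prenyl-distal OMOM is cleaved selectively with MgBr2·OEt2/n-PrSH, chelation- and sterics-controlled, to reach 9.
3. **Step 3.** Silylation selectivity for the prenyl-distal OH may be poor. Fallback: skip differentiation and carry 5 through Claisen–Schmidt to the 2′,6′-dihydroxychalcone. Let the catalyst and the steric difference control the oxa-Michael regiochemistry (6-prenyl versus 8-prenyl), separate the regioisomers, and then remove the remaining MOM groups as in step 11.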